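**Retrosynthetic overview**

1. Target 32 ⇐ pentacyclic keto sulfone 28 by three late adjustments: C13=O → C13=CH2, C19–SO2Ph → C19–H, and C1=C2 by selenoxide elimination.
2. 28 ⇐ bromo ketone 27 by one radical chain that closes ring C (C12–C11) and then, last of all rings, ring B (C9–C10). The enabling feature is the one-carbon bridge C13 between C12 and C14 of rings C/D, carried as a ketone: C12•–C13(=O)–C14–C8–C9=C11 is a 2-oxo-5-hexenyl radical that closes 6-endo and hands the radical to C9. The C17–C18 bridge with its endo C17–OH then leaves only the exo face of C9 open, and a removable PhSO2 group on C19 makes C10 the acceptor carbon.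
3. 27 ⇐ enol ether 23 by Claisen rearrangement (C14–C8, two adjacent quaternary centres); 23 ⇐ eastern β-keto lactone 22 (rings D/E) + western (Z)-allylic alcohol 13 (ring A) by Mitsunobu O-alkylation.
4. 13 ⇐ geranyl acetate 1 (Shi epoxidation, titanocene radical cyclization, Baeyer–Villiger ring expansion, B-alkyl Suzuki coupling); 22 ⇐ ethyl (S)-2-acetoxypropanoate 14 (Lacey–Dieckmann, Negishi coupling, epoxidation/SmI2, Dieckmann).
5. Ring order: A (carbocycle in step 2, expanded to the lactone in step 8), E (step 10), D (step 15), C and then B (both in step 19, B last).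

Key step: step 19

**Remarks**

- Numbering used throughout: ring A O–C3(=O)–C2=C1–C10(C19H3)–C5–C4(CH3)2; ring B C5–C6–C7–C8–C9–C10; ring C C8–C9–C11–C12–C13–C14; ring D C12–C13–C14–C17–C18; ring E C14–C15(=O)–O–C16–C17.
- Assumption: (Z)-3-iodobut-2-en-1-ol 11, the D-fructose-derived Shi ketone and ethyl (S)-2-acetoxypropanoate 14 are taken as purchasable.
- C12 is carried as a mixture of epimers in 19–27 (left open in the SMILES) because it becomes a planar radical in step 19; 4 is a mixture at C10.

**Western fragment (ring A)**

Step 1
Reactants: 1 geranyl acetate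
Product: 2 (R)-6,7-epoxygeranyl acetate
Conditions: D-fructose-derived Shi ketone (0.3 equiv), KHSO5, K2CO3, Bu4NHSO4, MeCN/CH2(OMe)2/aq. Na2B4O7, 0 °C
Reagents that add atoms: potassium peroxymonosulfate, [K+].[O-]S(=O)(=O)OO
Why: Shi epoxidation: the chiral dioxirane epoxidizes only the electron-rich C3=C4 alkene (the other one is deactivated by the allylic acetate) through the spiro transition state, which should set C3 as R.

Step 2
Reactants: 2 (R)-6,7-epoxygeranyl acetate
Product: 3 ring A hydroxy acetate
Conditions: Cp2TiCl2 (2.2 equiv), Mn dust, THF, rt; then aq. HCl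
Reagents that add atoms: none
Why: Titanocene-mediated radical epoxy-olefin cyclization: Cp2TiCl (trivalent titanium) opens the epoxide to the tertiary C4 radical, 6-endo addition to C5=C10 through a chair with the C3–O and C5–C6 bonds equatorial sets C5 cis to the C3 oxygen, and β-hydride elimination from the C10–titanium species leaves the exocyclic C10=C19 alkene.

Step 3
Reactants: 3 ring A hydroxy acetate
Product: 5 vinyl sulfone acetate, via iodo sulfone 4 (not isolated)
Conditions: PhSO2Na, I2, EtOAc/H2O, rt; then Et3N, CH2Cl2, rt
Reagents that add atoms: sodium benzenesulfinate, [Na+].[O-]S(=O)c1ccccc1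
Why: Iodosulfonylation followed by dehydroiodination: the sulfonyl radical adds to the terminal C19, iodine transfer gives the tertiary iodide, and Et3N removes the acidic C19 hydrogen to give the conjugated (E)-vinyl sulfone with the sulfonyl group turned away from the substituted C5 (no stereocentre is formed).

Step 4
Reactants: 5 vinyl sulfone acetate
Product: 6 vinyl sulfone diol
Conditions: K2CO3 (0.2 equiv), MeOH, 0 °C
Reagents that add atoms: none
Why: Base-catalysed transesterification removes the primary acetate, while the β,β-disubstituted vinyl sulfone is too hindered for methoxide addition and C3 and C5 are untouched.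

Step 5
Reactants: 6 vinyl sulfone diol
Product: 7 hydroxy aldehyde
Conditions: TEMPO (0.1 equiv), PhI(OAc)2, CH2Cl2, rt
Reagents that add atoms: none
Why: TEMPO/PhI(OAc)2 (oxoammonium) oxidation is selective for the primary C6 alcohol over the hindered secondary C3 alcohol, and the equatorial C5 substituent is the thermodynamically preferred one, so the C5 configuration should be retained.

Step 6
Reactants: 7 hydroxy aldehyde
Product: 8 hydroxy diene
Conditions: CH2I2, Zn, Ti(OiPr)4, THF, rt
Reagents that add atoms: diiodomethane, ICI
Why: Takai methylenation with the non-basic gem-dizinc reagent and Ti(OiPr)4 converts the aldehyde into the C6=C7 vinyl group without enolizing the adjacent C5 stereocentre.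

Step 7
Reactants: 8 hydroxy diene
Product: 9 vinyl ketone
Conditions: Dess–Martin periodinane, NaHCO3, CH2Cl2, rt
Reagents that add atoms: none
Why: Dess–Martin oxidation of the secondary C3 alcohol under buffered conditions gives the ketone needed for ring expansion and leaves C5 untouched.

Step 8
Reactants: 9 vinyl ketone
Product: 10 ring A lactone
Conditions: Me3SiOOSiMe3, Me3SiOTf (0.1 equiv), CH2Cl2, −40 °C
Reagents that add atoms: bis(trimethylsilyl) peroxide, C[Si](C)(C)OO[Si](C)(C)C
Why: Baeyer–Villiger ring expansion with a silyl peroxide that does not epoxidize the vinyl group: the tertiary C4 migrates with retention, inserting oxygen between C3 and C4 to give the seven-membered ring A lactone.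

Step 9
Reactants: 10 ring A lactone, 11 (Z)-3-iodobut-2-en-1-ol
Product: 13 western fragment, via alkylborane 12 (not isolated)
Conditions: 9-BBN, THF, 0 °C to rt; then 11, PdCl2(dppf) (0.05 equiv), AsPh3, Cs2CO3, DMF/H2O, rt
Reagents that add atoms: none
Why: Anti-Markovnikov hydroboration of the terminal vinyl group puts boron on C7, and the B-alkyl Suzuki–Miyaura coupling with 11 proceeds with retention of the vinyl iodide geometry, so the C8=C9 alkene should be (Z).

**Eastern fragment (rings D/E)**

Step 10
Reactants: 14 ethyl (S)-2-acetoxypropanoate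
Product: 15 (S)-5-methyltetronic acid
Conditions: LiN(SiMe3)2 (2.2 equiv), THF, −78 °C to rt; then aq. HCl
Reagents that add atoms: none
Why: Lacey–Dieckmann cyclization: the acetate enolate acylates the lactate ester carbonyl to close ring E as the tetronic acid, and the C16 stereocentre comes unchanged from (S)-lactate.

Step 11
Reactants: 15 (S)-5-methyltetronic acid
Product: 16 (S)-4-bromo-5-methylfuran-2(5H)-one
Conditions: (COBr)2, DMF (0.1 equiv), CH2Cl2, 0 °C to rt
Reagents that add atoms: oxalyl bromide, BrC(=O)C(=O)Br
Why: Vilsmeier-type bromination of the vinylogous acid converts the C17 enol into the vinyl bromide without touching C16.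

Step 12
Reactants: 16 (S)-4-bromo-5-methylfuran-2(5H)-one, 17 methyl 3-bromo-2-methylpropanoate
Product: 19 butenolide ester, via zinc reagent 18 (not isolated)
Conditions: 17, Zn dust, LiCl, THF, 40 °C; then 16, Pd(PPh3)4 (0.05 equiv), THF, 50 °C
Reagents that add atoms: none
Why: Negishi coupling of the β-zinc ester 18 (a zinc homoenolate that tolerates its own ester) with the vinyl bromide forms the C17–C18 bond, C12 being formed as a mixture of epimers that is erased in step 19.

Step 13
Reactants: 19 butenolide ester
Product: 20 epoxy lactone
Conditions: aq. NaOCl, pyridine, 0 °C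
Reagents that add atoms: sodium hypochlorite, [Na+].[O-]Cl
Why: Nucleophilic (Weitz–Scheffer-type) epoxidation: hypochlorite adds to C17 of the butenolide on the face opposite the C16 methyl group, so the epoxide oxygen, the future C17 hydroxyl, should be trans to that methyl.

Step 14
Reactants: 20 epoxy lactone
Product: 21 hydroxy lactone
Conditions: SmI2 (2.5 equiv), THF/MeOH, −78 °C
Reagents that add atoms: none
Why: Samarium diiodide reduces the α,β-epoxy lactone with cleavage of the C14–O bond only, which leaves the C17–O bond and its configuration in place and gives the β-hydroxy lactone.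

Step 15
Reactants: 21 hydroxy lactone
Product: 22 eastern fragment
Conditions: KOtBu (3 equiv), THF, 0 °C to rt; then aq. HCl
Reagents that add atoms: none
Why: Dieckmann condensation of the lactone enolate (C14) onto the methyl ester (C13) closes the five-membered ring D under thermodynamic control, driven by the stable β-keto lactone enolate, and only the cis ring fusion (C14–H syn to C17–OH) is strain-free.

**Fragment union and completion**

Step 16
Reactants: 22 eastern fragment, 13 western fragment
Product: 23 allyl enol ether
Conditions: PPh3, DIAD, toluene, 0 °C to rt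
Reagents that add atoms: none
Why: Mitsunobu reaction of the acidic enol of 22 with the primary allylic alcohol 13: C14 is tertiary and buried at the ring fusion, so alkylation should take place on the C13 enol oxygen with SN2 displacement at C11.

Step 17
Reactants: 23 allyl enol ether
Product: 24 Claisen product
Conditions: o-xylene, 140 °C, sealed tube
Reagents that add atoms: none
Why: Claisen rearrangement: C8 bonds to C14 on the convex face syn to the C17 hydroxyl (the only face that keeps rings D and E cis-fused) through a chair transition state in which the (Z)-alkene places the C8 methyl equatorial, which should set the two adjacent quaternary centres C14 and C8.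

Step 18
Reactants: 24 Claisen product
Product: 27 bromo ketone, via bis-silyl enol ether 25 (not isolated), via silyl ether bromo ketone 26 (not isolated)
Conditions: Me3SiOTf (2.5 equiv), Et3N, CH2Cl2, 0 °C; then N-bromosuccinimide, THF, −78 °C; then aq. HCl, THF
Reagents that add atoms: N-bromosuccinimide, O=C1CCC(=O)N1Br
Why: The C13 ketone can enolize only toward C12, so bromination of its trimethylsilyl enol ether gives the tertiary α-bromo ketone regiospecifically (either C12 epimer serves), and the acidic work-up frees the C17 hydroxyl that was silylated along the way.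

Step 19
Reactants: 27 bromo ketone
Product: 28 pentacyclic keto sulfone
Conditions: (Me3Si)3SiH (1.3 equiv) and AIBN (0.2 equiv) added by syringe pump over 8 h, benzene, 80 °C, 5 mM
Reagents that add atoms: none
Why: Radical chain: the silyl radical abstracts bromine to give the tertiary α-keto radical at C12, which adds 6-endo-trig to the unsubstituted terminus C11 of the C8 vinyl group and so closes ring C as a bicyclo[3.2.1]octan-8-one; the secondary C9 radical then adds 6-exo-trig to C10 of the exocyclic vinyl sulfone, which closes ring B, and the α-sulfonyl C19 radical takes hydrogen from the silane. The closest known reaction types are the 6-endo cyclization of 2-oxo-5-hexenyl radicals generated from α-halo ketones and the reductive radical cyclization onto vinyl sulfones. C12 is set by the bridge itself, because the three-carbon bridge can span C12 and C14 only on the face of ring D that carries C8, and C9 is set by the C17–C18 bridge and its endo hydroxyl, which block the endo lobe of the C9 radical, so that C10 enters exo (equatorial on ring C) and rings B and C become trans-fused. C10 is set in a chair-like transition state of ring B in which the C8 methyl is axial and both ring A bonds (C5–C4 and C10–C1) are equatorial, so that the sulfonylmethylene carbon (the future C19 methyl) turns axial, anti to H5 and syn to the C8 methyl, which gives the trans A/B fusion. The step needs 6-endo over 5-exo closure in the first cyclization, secured by the carbonyl inside the forming ring and by the strain of the alternative 7-norbornanone, and it needs both cyclizations to outrun hydrogen transfer, secured by slow addition of the poor donor (Me3Si)3SiH at high dilution. Polarity alternates correctly along the chain (electrophilic α-keto radical to a neutral alkene, nucleophilic alkyl radical to an electron-poor vinyl sulfone, electrophilic α-sulfonyl radical to a hydridic Si–H), and any reversible β-cleavage of the C9 radical back to a C14 radical is drained by the irreversible capture at the sulfone.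

Step 20
Reactants: 28 pentacyclic keto sulfone
Product: 29 methylidene sulfone
Conditions: Zn, CH2Br2, TiCl4, THF/CH2Cl2, 0 °C to rt
Reagents that add atoms: dibromomethane, BrCBr
Why: Lombardo methylenation: the non-basic zinc–titanium methylene reagent olefinates the hindered, non-enolizable bridging C13 ketone and tolerates both lactones, the sulfone and the free tertiary alcohol.

Step 21
Reactants: 29 methylidene sulfone
Product: 30 1,2-dihydro derivative of the target
Conditions: Na(Hg), Na2HPO4, MeOH/THF, −20 °C
Reagents that add atoms: none
Why: Reductive desulfonylation by electron transfer from sodium amalgam cleaves the C19–S bond and leaves the C10 methyl group, while the buffer keeps methoxide from opening the lactones and C10 is not involved.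

Step 22
Reactants: 30 1,2-dihydro derivative of the target
Product: 32 target, via selenide 31 (not isolated)
Conditions: LiN(SiMe3)2 (2.5 equiv), THF, −78 °C; PhSeBr; then H2O2, pyridine, CH2Cl2, 0 °C
Reagents that add atoms: none
Why: Only the ring A lactone has α-hydrogens (C2; C14 is quaternary), so its lithium enolate is selenated at C2 and selenoxide syn-elimination toward C1 installs the C1=C2 double bond without touching any stereocentre.

**Compound list**

1 | geranyl acetate, (2E)-3,7-dimethylocta-2,6-dien-1-yl acetate | CC(=O)OC/C=C(\C)CCC=C(C)C | starting material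
2 | (R)-6,7-epoxygeranyl acetate, (2E)-5-[(2R)-3,3-dimethyloxiran-2-yl]-3-methylpent-2-en-1-yl acetate | CC(=O)OC/C=C(\C)CC[C@H]1OC1(C)C | intermediate
3 | ring A hydroxy acetate, [(1S,3R)-3-hydroxy-2,2-dimethyl-6-methylidenecyclohexyl]methyl acetate (C3–OH and C5–CH2OAc cis) | C=C1CC[C@@H](O)C(C)(C)[C@H]1COC(C)=O | intermediate
4 | iodo sulfone, 3 with I on C10 and PhSO2 on C19 (C10 epimers) | O=S(=O)(c1ccccc1)CC2(I)CC[C@@H](O)C(C)(C)[C@H]2COC(C)=O | intermediate
5 | vinyl sulfone acetate, 3 with C10=C19H–SO2Ph, (E) (sulfonyl trans to C5) | O=S(=O)(c1ccccc1)/C=C2\CC[C@@H](O)C(C)(C)[C@H]2COC(C)=O | intermediate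
6 | vinyl sulfone diol, 5 without the acetyl group | O=S(=O)(c1ccccc1)/C=C2\CC[C@@H](O)C(C)(C)[C@H]2CO | intermediate
7 | hydroxy aldehyde, 6 with C6 as CHO | O=S(=O)(c1ccccc1)/C=C2\CC[C@@H](O)C(C)(C)[C@H]2C=O | intermediate
8 | hydroxy diene, 7 with the C6=C7 vinyl group on C5 | O=S(=O)(c1ccccc1)/C=C2\CC[C@@H](O)C(C)(C)[C@H]2C=C | intermediate
9 | vinyl ketone, 8 with C3=O | O=S(=O)(c1ccccc1)/C=C2\CCC(=O)C(C)(C)[C@H]2C=C | intermediate
10 | ring A lactone, (6S)-6-ethenyl-7,7-dimethyl-5-[(E)-(phenylsulfonyl)methylidene]oxepan-2-one | O=S(=O)(c1ccccc1)/C=C2\CCC(=O)OC(C)(C)[C@H]2C=C | intermediate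
11 | (Z)-3-iodobut-2-en-1-ol | OC/C=C(C)\I | starting material
12 | alkylborane, 10 with C7 bound to the boron of 9-BBN | O=S(=O)(c1ccccc1)/C=C2\CCC(=O)OC(C)(C)[C@H]2CCB3C4CCCC3CCC4 | intermediate
13 | western fragment, (6S)-6-[(3Z)-5-hydroxy-3-methylpent-3-en-1-yl]-7,7-dimethyl-5-[(E)-(phenylsulfonyl)methylidene]oxepan-2-one | O=S(=O)(c1ccccc1)/C=C2\CCC(=O)OC(C)(C)[C@H]2CC/C(C)=C\CO | intermediate
14 | ethyl (S)-2-acetoxypropanoate | CCOC(=O)[C@H](C)OC(C)=O | starting material
15 | (S)-5-methyltetronic acid, (5S)-4-hydroxy-5-methylfuran-2(5H)-one | OC1=CC(=O)O[C@H]1C | intermediate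
16 | (5S)-4-bromo-5-methylfuran-2(5H)-one | BrC1=CC(=O)O[C@H]1C | intermediate
17 | methyl 3-bromo-2-methylpropanoate (racemic) | COC(=O)C(C)CBr | starting material
18 | zinc reagent, (3-methoxy-2-methyl-3-oxopropyl)zinc bromide | COC(=O)C(C)C[Zn]Br | intermediate
19 | butenolide ester, methyl 2-methyl-3-[(2S)-2-methyl-5-oxo-2,5-dihydrofuran-3-yl]propanoate (C12 epimers) | COC(=O)C(C)CC1=CC(=O)O[C@H]1C | intermediate
20 | epoxy lactone, C14–C17 epoxide of 19 with the oxygen trans to the C16 methyl | COC(=O)C(C)C[C@@]12O[C@@H]1C(=O)O[C@H]2C | intermediate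
21 | hydroxy lactone, methyl 3-[(2S,3R)-3-hydroxy-2-methyl-5-oxooxolan-3-yl]-2-methylpropanoate (C17–OH trans to C16–CH3) | COC(=O)C(C)C[C@@]1(O)CC(=O)O[C@H]1C | intermediate
22 | eastern fragment, cis-fused rings D/E β-keto lactone (C14–H syn to C17–OH, C16–CH3 trans to C17–OH, keto form drawn) | CC1C[C@]2(O)[C@H](C)OC(=O)[C@@H]2C1=O | intermediate
23 | allyl enol ether, 22 O-alkylated on the C13 enol oxygen by C11 of 13 | CC1C[C@]2(O)[C@H](C)OC(=O)C2=C1OC/C=C(C)\CC[C@H]3/C(=C/S(=O)(=O)c4ccccc4)CCC(=O)OC3(C)C | intermediate
24 | Claisen product, C14-quaternary β-keto lactone whose C8 carries CH3, the C9=C11 vinyl group and the C7–C6 chain to ring A | C=C[C@](C)(CC[C@H]1/C(=C/S(=O)(=O)c2ccccc2)CCC(=O)OC1(C)C)[C@]12C(=O)O[C@@H](C)[C@@]1(O)CC(C)C2=O | intermediate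
25 | bis-silyl enol ether, 24 as C12=C13–OSiMe3 with C17–OSiMe3 | C=C[C@](C)(CC[C@H]1/C(=C/S(=O)(=O)c2ccccc2)CCC(=O)OC1(C)C)[C@]12C(=O)O[C@@H](C)[C@@]1(O[Si](C)(C)C)CC(C)=C2O[Si](C)(C)C | intermediate
26 | silyl ether bromo ketone, 27 with C17–OSiMe3 | C=C[C@](C)(CC[C@H]1/C(=C/S(=O)(=O)c2ccccc2)CCC(=O)OC1(C)C)[C@]12C(=O)O[C@@H](C)[C@@]1(O[Si](C)(C)C)CC(C)(Br)C2=O | intermediate
27 | bromo ketone, 24 with Br on C12 | C=C[C@](C)(CC[C@H]1/C(=C/S(=O)(=O)c2ccccc2)CCC(=O)OC1(C)C)[C@]12C(=O)O[C@@H](C)[C@@]1(O)CC(C)(Br)C2=O | intermediate
28 | pentacyclic keto sulfone, 1,2-dihydro derivative of the target with C13=O and C19H2–SO2Ph | O=C1[C@@]2(C)C[C@H]3[C@]4(CS(=O)(=O)c5ccccc5)CCC(=O)OC(C)(C)[C@H]4CC[C@]3(C)[C@@]13C(=O)O[C@@H](C)[C@@]3(O)C2 | intermediate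
29 | methylidene sulfone, 28 with C13=CH2 | C=C1[C@@]2(C)C[C@H]3[C@]4(CS(=O)(=O)c5ccccc5)CCC(=O)OC(C)(C)[C@H]4CC[C@]3(C)[C@@]13C(=O)O[C@@H](C)[C@@]3(O)C2 | intermediate
30 | 1,2-dihydro derivative of the target | C=C1[C@@]2(C)C[C@H]3[C@]4(C)CCC(=O)OC(C)(C)[C@H]4CC[C@]3(C)[C@@]13C(=O)O[C@@H](C)[C@@]3(O)C2 | intermediate
31 | selenide, 30 with PhSe on C2 (C2 epimers) | C=C1[C@@]2(C)C[C@H]3[C@]4(C)CC([Se]c5ccccc5)C(=O)OC(C)(C)[C@H]4CC[C@]3(C)[C@@]13C(=O)O[C@@H](C)[C@@]3(O)C2 | intermediate
32 | target | C=C1[C@@]2(C)C[C@H]3[C@]4(C)C=CC(=O)OC(C)(C)[C@H]4CC[C@]3(C)[C@@]13C(=O)O[C@@H](C)[C@@]3(O)C2 | target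

**Count and risks**

Total step count: 22. Longest linear sequence: 16 steps (steps 1–9, then 16–22, from geranyl acetate); the eastern fragment takes 6 steps (10–15).

Steps most likely to fail:

- **Step 19.** Ring B may close too slowly: the C9 radical may take hydrogen (from the silane or from the allylic C5–H by 1,5-shift) or undergo β-cleavage first, and facial control at C10 may be incomplete. The fallback sets out from 27 and comes back at 28. A copper-catalysed bromine-atom-transfer cyclization (CuBr, tris(2-pyridylmethyl)amine, benzene, 60 °C) would close ring C alone and store the chain end as a secondary bromide, the tetracyclic C9 bromide F1. Ring B would then be closed in a separate operation by a zinc-mediated radical conjugate addition of the Luche type onto the vinyl sulfone (Zn, CuI, EtOH/H2O, sonication), where no hydrogen-atom donor is in solution.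

- **Step 17.** Chair and boat transition states may compete, which would erode the configuration at C8, and the rearrangement has to form two adjacent quaternary centres. The fallback sets out from 10 and 22 and comes back at 24. (E)-3-Iodobut-2-en-1-ol in the coupling of step 9 would give the (E)-allylic alcohol F2, Mitsunobu coupling with 22 would give the (E)-enol ether F3, and a rearrangement that prefers the boat would then carry F3 to 24, so that the other transition-state geometry is used by design.

- **Step 16.** Alkylation may go to carbon (C14) or through SN2′ attack instead of to the C13 enol oxygen. The fallback sets out from 22 and comes back at 23. (COCl)2 with catalytic DMF would turn the enol into the vinylogous acid chloride F4, and the sodium alkoxide of 13 (NaH, THF, 0 °C) would replace the chloride by addition–elimination, which can only give the O-linked product.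

Further compounds
F1 | step 19 | tetracyclic C9 bromide (ring C closed, ring B open, C9 epimers) | O=C1[C@@]2(C)CC(Br)[C@](C)(CC[C@H]3/C(=C/S(=O)(=O)c4ccccc4)CCC(=O)OC3(C)C)[C@@]15C(=O)O[C@@H](C)[C@@]5(O)C2
F2 | step 17 | (E)-allylic alcohol, (3E)-isomer of 13 | O=S(=O)(c1ccccc1)/C=C2\CCC(=O)OC(C)(C)[C@H]2CC/C(C)=C/CO
F3 | step 17 | (E)-enol ether, (E)-isomer of 23 | CC1C[C@]2(O)[C@H](C)OC(=O)C2=C1OC/C=C(C)/CC[C@H]3/C(=C/S(=O)(=O)c4ccccc4)CCC(=O)OC3(C)C
F4 | step 16 | vinylogous acid chloride, 22 with Cl on C13 and C13=C14 | CC1C[C@]2(O)[C@H](C)OC(=O)C2=C1Cl
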